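Compound numbers used throughout: ring A building block 1 → ketal 2; ring B building block 3 → 4 → 5 → 6 → Grignard reagent 7; key adduct 8; quinol 9 (not isolated); phenol 10; target 11.

## The problem

Target 11 is a diarylmethane: ring A (3-bromo-4-hydroxyphenyl) and ring B (3,5-dibromo-4-hydroxyphenyl) are joined through one CH2 group at C1 of each ring, and both hydroxyls lie para to the bridge. It has no stereocentre, so there is nothing to relay or control. The one stereocentre that arises on the way (C1 of ring A in dienol 8) is transient. The real difficulty is positional: three bromines are spread unevenly, one at C3 of ring A and two at C3 and C5 of ring B. The four positions ortho to oxygen in the parent bisphenol are almost equivalent, so bromination after the union cannot be trusted to stop at this pattern. A classical Friedel–Crafts benzylation of a 2-bromophenol derivative must also choose between ortho and para attack. The three aryl C–Br bonds rule out catalytic hydrogenation and forcing dissolving-metal conditions, and they make any magnesium, lithium or palladium step a chemoselectivity question. The electron-rich bis(4-hydroxyphenyl)methane unit is open to acid-induced transbenzylation and to oxidation at the benzylic carbon. The enabling feature is that C1 of ring A is para to the oxygen-bearing C4, with C3–Br next to C4. Ring A can therefore be written as a cyclohexadienone with a dimethyl ketal at C4 and a carbonyl at C1, which is an electrophile at exactly the carbon that must receive the benzyl group.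

## Retrosynthesis

**11 ⇒ 10.** The ring B O–CH3 bond is cut. The ring B hydroxyl must be masked because a benzylic organometallic cannot carry a phenolic proton, and a para-oxidobenzyl halide would collapse to a quinone methide. A methyl ether is chosen over acetal or silyl groups because it survives chlorination, magnesium insertion, aqueous acid and zinc. The 2,6-dibromoanisole in 10 is twisted out of conjugation and should cleave readily under Lewis-acid conditions. Only one ether has to be cleaved, because ring A arrives as the free phenol.

**10 ⇒ 8 (through 9).** No skeletal bond is cut here; the oxidation state of ring A is changed. Phenol 10 is the two-electron reduction product of p-quinol 9, and 9 is the hydrolysis product of ketal 8. C4–O of ring A is the former ketal carbon and C1 carries the extra hydroxyl. The neighbouring option, direct ionic reduction of 8, would give the ring A methyl ether and add a second demethylation; it would also run through cations prone to benzyl shift in the absence of water. The forward step must hydrolyse the ketal without benzyl migration and remove the C1 hydroxyl without touching three C–Br bonds.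

**8 ⇒ 2 + 7.** The bond between the methylene carbon and C1 of ring A is cut, with ring A as the electrophile (3-bromo-4,4-dimethoxycyclohexa-2,5-dien-1-one, 2) and the ring B benzylic carbon as the nucleophile ((3,5-dibromo-4-methoxybenzyl)magnesium chloride, 7). The same cut with normal polarity, benzyl cation onto a bromophenol ether, leaves an ortho/para choice. The cut on the other side of the methylene would need an aryl metal on the dibrominated ring. Here the carbonyl of 2 fixes the site of union and the bromine of 2 already sits next to the ketal carbon. Each precursor holds one ring with all its bromines in place. The forward reaction must be a clean 1,2-addition.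

**7 ⇒ 6 ⇒ 5 ⇒ 4 ⇒ 3.** These are functional-group changes at one carbon: C–Mg from C–Cl (chloride 6), C–Cl from C–OH (alcohol 5), the alcohol from aldehyde 4, and 4 by O-methylation of commercial 3,5-dibromo-4-hydroxybenzaldehyde 3. The chloride is preferred to the bromide because it gives less homocoupling on magnesium insertion. 3 is bought with both bromines flanking the hydroxyl, so no bromination is needed.

**2 ⇒ 1.** The second C4–OMe bond is cut and the C1 carbonyl is returned to a phenol. Commercial 3-bromo-4-methoxyphenol 1 has the bromine ortho to the methoxy group, so oxidative dearomatization in methanol places the ketal next to C–Br. The alternative, monohydrolysis of a bromoquinone bisketal, is a step longer and is kept as a fallback.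

## Roads not taken

**Alternative 1:** The cut goes through ring A itself (bonds C1–C2 and C5–C6). A [4+2] cycloaddition of the bromo siloxy diene A3 with the aryl ethynyl ketone A2, followed by loss of methanol and desilylation, would give benzophenone A1.
- Merits: the para relation of hydroxyl and bridge carbon and the ortho bromine follow from the polarization of diene and dienophile. No aromatic substitution on ring A is needed, and the ring A phenol is free at once.
- Weak points: A3 is not a stock reagent. It is a hydrolytically fragile, doubly oxygenated bromodiene whose bromine lowers its reactivity, and making it costs at least two steps. A2 needs two more steps from aldehyde 4 (alkynylation, oxidation). A1 sits at the ketone oxidation level, so a deoxygenation of a diaryl ketone flanked by deactivated rings must follow, then the demethylation.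
- Comparison: regiochemical certainty is equal to the chosen plan. The chosen plan buys both benzene rings with their bromines, reaches the CH2 oxidation level directly, and is several steps shorter.

**Alternative 2:** The cut is at the three C–Br bonds, made last. Oxidative bromination (KBr, H2O2, catalytic NH4VO3) of the tert-butyl-blocked bisphenol A5 would fill every free position ortho to oxygen and give A4. De-tert-butylation would then give the target.
- Merits: no protecting groups, cheap bromide as the bromine source, a biomimetic logic, and possibly the lowest step count of all if A5 were in hand.
- Weak points: A5 is itself an unsymmetrical diarylmethane, so the regiocontrolled union is postponed, not solved. Electrophilic bromine can attack a 4-hydroxybenzyl unit ipso to the bridge and cleave it, or oxidize it towards a quinone methide. Removing the tert-butyl group needs a strong Lewis acid such as AlCl3 in an arene solvent, conditions under which the tribrominated diarylmethane can suffer transbenzylation and bromine migration.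
- Comparison: this road is better in atom and protecting-group economy. The chosen plan sets against it that every bromine is bought in place, no electrophilic bromine ever meets the bisphenol, and the only Lewis acid used on the assembled skeleton is BBr3 at low temperature.

**Alternative 3:** The cut is at the bond from the methylene carbon to C1 of ring B. The tosylhydrazone A7 of the ring A aldehyde would be heated with base and the ring B boronic acid A8. The diazoalkane inserts into the C–B bond, and protodeboronation would give bis-anisole A6. Double demethylation then gives the target.
- Merits: no transition metal, so all aryl bromides are safe. The site of union is fixed. The sequence is very short: hydrazone formation, coupling, demethylation. In step count this road is at least as good as the chosen one and probably shorter.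
- Weak points: A8 is not a stock reagent, and installing boron para to the methoxy group of a polybrominated anisole runs against the usual preference of halogen–metal exchange for positions next to oxygen. The coupling needs about 110 °C, where an electron-rich aryldiazomethane can divert to azine formation, and the electron-poor aryl group of A8 migrates less readily. Two methyl ethers must be cleaved at the end.
- Comparison: the chosen plan sets against this that it uses only stock building blocks with the bromines in place, runs its bond-forming step at −78 °C, and delivers ring A as the free phenol so that one ether cleavage suffices.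

Key step: step 6

Assumption: Grignard reagent 7 is prepared and used at once as a titrated ethereal solution; it counts as the product of step 5 although it is never isolated neat.

## Route

Step 1
Reactants: 1 3-bromo-4-methoxyphenol
Product: 2 3-bromo-4,4-dimethoxycyclohexa-2,5-dien-1-one
Conditions: PhI(OAc)2 (1.1 equiv), MeOH, 0 °C to rt; NaHCO3 work-up
Reagents that add atoms: methanol, CO
Why: Oxidative dearomatization of a para-methoxyphenol by a trivalent iodine reagent; methanol adds at the methoxy-bearing para carbon to give the quinone monoketal, so the ketal lands next to the bromine that was ortho to the methoxy group.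

Step 2
Reactants: 3 3,5-dibromo-4-hydroxybenzaldehyde
Product: 4 3,5-dibromo-4-methoxybenzaldehyde
Conditions: MeI, K2CO3, DMF, 50 °C
Reagents that add atoms: iodomethane, CI
Why: Williamson ether synthesis; the acidic 2,6-dibromophenol is fully deprotonated by carbonate, and the hindered phenoxide is still alkylated by the small electrophile in a dipolar aprotic solvent.

Step 3
Reactants: 4 3,5-dibromo-4-methoxybenzaldehyde
Product: 5 (3,5-dibromo-4-methoxyphenyl)methanol
Conditions: NaBH4, MeOH, 0 °C
Reagents that add atoms: none
Why: Borohydride reduction of an aryl aldehyde; aryl bromides and the methyl ether are inert.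

Step 4
Reactants: 5 (3,5-dibromo-4-methoxyphenyl)methanol
Product: 6 1,3-dibromo-5-(chloromethyl)-2-methoxybenzene
Conditions: SOCl2, cat. DMF, CH2Cl2, 0 °C to rt
Reagents that add atoms: thionyl chloride, O=S(Cl)Cl
Why: Chlorodehydroxylation of a primary benzylic alcohol through its chlorosulfite with chloride displacement; the two electron-withdrawing bromines temper the benzylic cation, so self-alkylation is not expected.

Step 5
Reactants: 6 1,3-dibromo-5-(chloromethyl)-2-methoxybenzene
Product: 7 (3,5-dibromo-4-methoxybenzyl)magnesium chloride (ethereal solution)
Conditions: Mg turnings (I2-activated, excess), Et2O, 0 °C, slow addition of 6 at high dilution; titrate and use at once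
Reagents that add atoms: magnesium, [Mg]
Why: Grignard formation by oxidative insertion of magnesium into the benzylic C–Cl bond, which is far faster than insertion into aryl C–Br bonds at 0 °C; the chloride, dilution and slow addition hold back Wurtz homocoupling.

Step 6
Reactants: 2 3-bromo-4,4-dimethoxycyclohexa-2,5-dien-1-one, 7 (3,5-dibromo-4-methoxybenzyl)magnesium chloride
Product: 8 3-bromo-1-(3,5-dibromo-4-methoxybenzyl)-4,4-dimethoxycyclohexa-2,5-dien-1-ol (racemic)
Conditions: 7 (1.3 equiv, Et2O) added to 2 in THF, −78 °C; sat. aq. NH4Cl, −78 °C to rt
Reagents that add atoms: none
Why: Polar 1,2-addition: magnesium coordinates the carbonyl oxygen of 2 and the benzylic carbon of 7 attacks the carbonyl carbon, which becomes C1 of ring A carrying the new CH2–C1 bond. The closest known reaction type is the 1,2-addition of Grignard and organolithium reagents to quinone monoketals, which gives p-quinol ketals. No ring is closed. One stereocentre arises at the carbinol carbon; nothing in 2 distinguishes its two faces, so 8 is racemic, and the centre is erased in step 7. The step needs 1,2-selectivity over addition–elimination at the bromine-bearing beta carbon and over conjugate addition at the unsubstituted beta carbon; the first is shielded by the adjacent quaternary ketal carbon, and both are slow for a copper-free Grignard reagent at −78 °C, where attack at the unhindered carbonyl is fastest. Attack through the benzylic carbon and not through the ring of 7 is the normal course with an unhindered ketone. The vinylic and aryl C–Br bonds and the ketal are inert to the reagent at this temperature, and because the carbonyl fixes the site of union no ortho/para question arises.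

Step 7
Reactants: 8 3-bromo-1-(3,5-dibromo-4-methoxybenzyl)-4,4-dimethoxycyclohexa-2,5-dien-1-ol
Product: 10 2-bromo-4-(3,5-dibromo-4-methoxybenzyl)phenol, via racemic bromo p-quinol 9 (not isolated)
Conditions: AcOH–H2O–THF, rt; then Zn dust, rt
Reagents that add atoms: water, O
Why: Acid hydrolysis of the quinol ketal (the carbonyl oxygen of 9 comes from water) followed by zinc–acetic acid reductive aromatization of the p-quinol: two-electron reduction of the dienone expels the C4 hydroxyl as water and the phenol forms directly; bromine on sp2 carbon is not expected to be touched at room temperature, and the stereocentre disappears.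

Step 8
Reactants: 10 2-bromo-4-(3,5-dibromo-4-methoxybenzyl)phenol
Product: 11 2,6-dibromo-4-(3-bromo-4-hydroxybenzyl)phenol (target)
Conditions: BBr3 (3 equiv), CH2Cl2, −78 °C to rt; H2O quench
Reagents that add atoms: none
Why: Lewis-acid cleavage of an aryl methyl ether (boron coordinates oxygen, bromide attacks the methyl group); the twisted 2,6-dibromoanisole cleaves readily, and aryl bromides and the diarylmethane link tolerate BBr3 at or below room temperature.

## Compound list

1 | 3-bromo-4-methoxyphenol | COc1ccc(O)cc1Br | starting material
2 | 3-bromo-4,4-dimethoxycyclohexa-2,5-dien-1-one | COC1(OC)C=CC(=O)C=C1Br | intermediate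
3 | 3,5-dibromo-4-hydroxybenzaldehyde | O=Cc1cc(Br)c(O)c(Br)c1 | starting material
4 | 3,5-dibromo-4-methoxybenzaldehyde | COc1c(Br)cc(C=O)cc1Br | intermediate
5 | (3,5-dibromo-4-methoxyphenyl)methanol | COc1c(Br)cc(CO)cc1Br | intermediate
6 | 1,3-dibromo-5-(chloromethyl)-2-methoxybenzene | COc1c(Br)cc(CCl)cc1Br | intermediate
7 | (3,5-dibromo-4-methoxybenzyl)magnesium chloride | COc1c(Br)cc(C[Mg]Cl)cc1Br | intermediate
8 | 3-bromo-1-(3,5-dibromo-4-methoxybenzyl)-4,4-dimethoxycyclohexa-2,5-dien-1-ol (racemic) | COC1(OC)C=CC(O)(Cc2cc(Br)c(OC)c(Br)c2)C=C1Br | intermediate
9 | 2-bromo-4-(3,5-dibromo-4-methoxybenzyl)-4-hydroxycyclohexa-2,5-dien-1-one (racemic) | O=C1C=CC(O)(Cc2cc(Br)c(OC)c(Br)c2)C=C1Br | intermediate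
10 | 2-bromo-4-(3,5-dibromo-4-methoxybenzyl)phenol | Oc1ccc(Cc2cc(Br)c(OC)c(Br)c2)cc1Br | intermediate
11 | 2,6-dibromo-4-(3-bromo-4-hydroxybenzyl)phenol | Oc1ccc(Cc2cc(Br)c(O)c(Br)c2)cc1Br | target

## Step count and least certain steps

Total steps: 8. Longest linear sequence: 7 (steps 2, 3, 4, 5, 6, 7, 8 from 3); the ring A branch adds step 1.

**Step 6 (key step).**
- Risk: single-electron transfer from the benzylic reagent to the electron-poor dienone would cause homocoupling of the benzyl fragment and reduction of the dienone. Conjugate addition–elimination at the bromine-bearing carbon could also compete, since that carbon is a vinylogous acyl bromide position.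
- Fallback: it sets out from aldehyde 4 and uses the opposite, conventional polarity with the position fixed by a halogen. Iodine–magnesium exchange on commercial 2-bromo-4-iodoanisole with iPrMgCl·LiCl (THF, −20 °C; iodine exchanges before bromine) should give (3-bromo-4-methoxyphenyl)magnesium chloride F1. Its addition to 4 should give the racemic carbinol (3-bromo-4-methoxyphenyl)(3,5-dibromo-4-methoxyphenyl)methanol F2. Ionic hydrogenation of this doubly benzylic alcohol (Et3SiH, CF3CO2H, CH2Cl2) should give 2-bromo-4-(3,5-dibromo-4-methoxybenzyl)-1-methoxybenzene F3, the structure labelled A6 above. BBr3 should then cleave both ethers, and the fallback returns to the route at target 11.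

**Step 5.**
- Risk: Wurtz homocoupling of the benzylic chloride with the reagent already formed, and slow insertion of magnesium into the aryl C–Br bonds once the chloride is consumed, would lower the titre and contaminate the reagent.
- Fallback: it sets out from chloride 6. Direct insertion of zinc dust in the presence of LiCl (THF, rt) should give (3,5-dibromo-4-methoxybenzyl)zinc chloride F4 without touching aryl bromides and with little homocoupling. With MgCl2 as Lewis-acid promoter this reagent should add to the carbonyl of 2, returning to the route at dienol 8 and keeping the key disconnection.

**Step 7.**
- Risk: reductive loss of bromine under zinc, above all from the bromine alpha to the dienone carbonyl at the quinol stage. An acid-triggered 1,2-shift of the benzyl group (quinol or dienone–phenol rearrangement) could also occur before reduction if hydrolysis needs stronger acid than aqueous acetic acid.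
- Fallback: it sets out from ketal 8 and avoids electron-transfer reagents. After hydrolysis and isolation of quinol 9, 1,2-reduction of the carbonyl (NaBH4, CeCl3·7H2O, MeOH, −78 °C) should give 2-bromo-4-(3,5-dibromo-4-methoxybenzyl)cyclohexa-2,5-diene-1,4-diol F5 as a diastereomer mixture. Catalytic acid (TsOH, CH2Cl2, rt) should ionize the tertiary doubly allylic hydroxyl, and loss of the C1 proton should give the aromatic ring, returning to the route at phenol 10.

**Step 1.**
- Risk: hydrolysis of the monoketal to the bromoquinone during work-up or chromatography, and over-oxidation if water is present.
- Fallback: it sets out from commercial 2-bromo-1,4-dimethoxybenzene. Anodic oxidation in methanolic KOH should give the bisketal 2-bromo-3,3,6,6-tetramethoxycyclohexa-1,4-diene F6. Its monohydrolysis (aqueous AcOH, acetone) should spare the ketal next to the bromine-bearing carbon, because ionization there places no positive charge on the bromine-bearing carbon and is the slower one. This returns to the route at ketal 2.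

## Further compounds

F1 | step 6 | (3-bromo-4-methoxyphenyl)magnesium chloride | COc1ccc([Mg]Cl)cc1Br
F2 | step 6 | (3-bromo-4-methoxyphenyl)(3,5-dibromo-4-methoxyphenyl)methanol (racemic) | COc1ccc(C(O)c2cc(Br)c(OC)c(Br)c2)cc1Br
F3 | step 6 | 2-bromo-4-(3,5-dibromo-4-methoxybenzyl)-1-methoxybenzene | COc1ccc(Cc2cc(Br)c(OC)c(Br)c2)cc1Br
F4 | step 5 | (3,5-dibromo-4-methoxybenzyl)zinc chloride | COc1c(Br)cc(C[Zn]Cl)cc1Br
F5 | step 7 | 2-bromo-4-(3,5-dibromo-4-methoxybenzyl)cyclohexa-2,5-diene-1,4-diol (diastereomer mixture, racemic) | OC1C=CC(O)(Cc2cc(Br)c(OC)c(Br)c2)C=C1Br
F6 | step 1 | 2-bromo-3,3,6,6-tetramethoxycyclohexa-1,4-diene | COC1(OC)C=CC(OC)(OC)C(Br)=C1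
A1 | alternative 1 | (3-bromo-4-hydroxyphenyl)(3,5-dibromo-4-methoxyphenyl)methanone | Oc1ccc(cc1Br)C(=O)c1cc(Br)c(OC)c(Br)c1
A2 | alternative 1 | 1-(3,5-dibromo-4-methoxyphenyl)prop-2-yn-1-one | C#CC(=O)c1cc(Br)c(OC)c(Br)c1
A3 | alternative 1 | 2-bromo-1-methoxy-3-(trimethylsilyloxy)buta-1,3-diene | COC=C(Br)C(=C)O[Si](C)(C)C
A4 | alternative 2 | 2-bromo-6-tert-butyl-4-(3,5-dibromo-4-hydroxybenzyl)phenol | CC(C)(C)c1cc(Cc2cc(Br)c(O)c(Br)c2)cc(Br)c1O
A5 | alternative 2 | 2-tert-butyl-4-(4-hydroxybenzyl)phenol | CC(C)(C)c1cc(Cc2ccc(O)cc2)ccc1O
A6 | alternative 3 | 2-bromo-4-(3,5-dibromo-4-methoxybenzyl)-1-methoxybenzene | COc1ccc(Cc2cc(Br)c(OC)c(Br)c2)cc1Br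
A7 | alternative 3 | N'-[(E)-(3-bromo-4-methoxyphenyl)methylidene]-4-methylbenzenesulfonohydrazide | COc1ccc(/C=N/NS(=O)(=O)c2ccc(C)cc2)cc1Br
A8 | alternative 3 | (3,5-dibromo-4-methoxyphenyl)boronic acid | COc1c(Br)cc(B(O)O)cc1Br
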